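## Retrosynthetic overview
1. Cleave the ester C(=O)–O bond at the ring CH2O. This gives 9'-hydroxyabscisic acid and the (S)-monomethyl ester of 3-hydroxy-3-methylglutaric acid.
2. Cleave the C9'–O bond of 9'-hydroxyabscisic acid (key step). This gives (S)-(+)-abscisic acid; hydroxylating the ring methyl that is trans to the 1'-OH makes C6' stereogenic.
3. The (S)-half ester comes from enzymatic desymmetrisation of the prochiral dimethyl ester, which is made from 3-hydroxy-3-methylglutaric acid and methanol.
4. Rings: the single cyclohexenone ring, C1' and the Z,E-dienoic acid are bought with abscisic acid. No ring and no C–C bond is formed, and every step makes or breaks only C–O bonds.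

Assumption: the SMILES is read literally. The ring is (1'R,6'S), so the CH2O group is trans to the 1'-OH and cis to the side chain. This is position 9' in abscisic acid numbering, not the 8' methyl that the native plant P450 oxidises. The glutarate carbon is (R).

## Route

Step 1
Reactants: 1 3-hydroxy-3-methylglutaric acid (meglutol)
Product: 2 dimethyl 3-hydroxy-3-methylglutarate
Conditions: MeOH (solvent), H2SO4 (5 mol%), 40 °C
Reagents that add atoms: methanol, CO
Why: Fischer esterification; both carboxyl groups esterify in excess methanol at a temperature where the tertiary beta-hydroxyl group does not dehydrate, and the product is still prochiral, so no stereocenter arises.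

Step 2
Reactants: 2 dimethyl 3-hydroxy-3-methylglutarate
Product: 3 (S)-3-hydroxy-5-methoxy-3-methyl-5-oxopentanoic acid
Conditions: pig liver esterase, phosphate buffer pH 7.5, pH-stat 1 M NaOH (1.0 equiv), 25 °C; then HCl to pH 2.5, EtOAc
Reagents that add atoms: water, O
Why: Enzymatic desymmetrising ester hydrolysis; the esterase accepts only one of the two enantiotopic CH2CO2Me arms, which is the established access to the (S)-half ester in high ee, and the carboxylate formed is not hydrolysed further, so the carbinol stereocenter is set here.

Step 3
Reactants: 4 (S)-(+)-abscisic acid
Product: 5 (2Z,4E)-5-[(1R,6S)-1-hydroxy-6-(hydroxymethyl)-2,6-dimethyl-4-oxocyclohex-2-en-1-yl]-3-methylpenta-2,4-dienoic acid (9'-hydroxyabscisic acid)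
Conditions: re-engineered 9'-selective CYP707A3 variant plus its reductase ATR2 (clarified lysate), NADP+ (cat.), glucose dehydrogenase, D-glucose (1.5 equiv), air, phosphate buffer pH 6.5, 25 °C; extract at pH 3 (EtOAc, 4 °C), use at once
Reagents that add atoms: dioxygen, O=O
Why: Proposed new method: this is a P450 C–H hydroxylation, in which the tetravalent iron-oxo porphyrin radical cation abstracts a hydrogen atom and the oxygen rebounds with retention; the site is moved from the native 8' methyl (cis to 1'-OH, axial, anti to the side chain) to the geminal 9' methyl (trans to 1'-OH, equatorial, cis to the side chain); the wild-type enzyme already gives 5 as a minor product, so both methyl carbons, only about 2.5 Å apart, lie within reach of the oxo ligand; a ring tilt of 1 to 2 Å should therefore invert the ratio, and it is sought by saturation mutagenesis of the first-shell residues that pack against C7', C8' and C9', with an LC-MS screen for 5 against phaseic acid; oxidising this one of the two diastereotopic methyl groups makes C6' stereogenic as (S), while C1' is untouched and its descriptor changes from S to R only through CIP priorities; the enone, the dienoic acid and the weaker allylic C–H bonds are spared because positioning, not bond strength, decides the site; the closest known reaction types are the native CYP707A 8'-hydroxylation of 4 and the redirection of bacterial P450 variants between neighbouring terpenoid C–H positions by directed evolution.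

Step 4
Reactants: 3 (S)-3-hydroxy-5-methoxy-3-methyl-5-oxopentanoic acid; 5 9'-hydroxyabscisic acid
Product: 7 (2Z,4E)-5-[(1R,6S)-1-hydroxy-6-({[(3R)-3-hydroxy-5-methoxy-3-methyl-5-oxopentanoyl]oxy}methyl)-2,6-dimethyl-4-oxocyclohex-2-en-1-yl]-3-methylpenta-2,4-dienoic acid (target), via symmetric anhydride 6 (not isolated)
Conditions: 3 (4 equiv), N,N'-dicyclohexylcarbodiimide (2 equiv), CH2Cl2, 0 °C, 30 min, filter; then 5 (1 equiv), pyridine (3 equiv), 4-(dimethylamino)pyridine (0.2 equiv), CH2Cl2, 0 °C to rt; H2O quench
Reagents that add atoms: none
Why: Steglich-type acylation with a preformed symmetric anhydride under nucleophilic catalysis; only the single primary alcohol of 5 reacts and both tertiary alcohols are inert, no carbodiimide is left to activate the dienoic acid, the weakly basic medium keeps oxa-Michael closure of 5 slower than acylation, and no stereocenter is touched (the glutarate descriptor changes from S to R only through CIP priorities).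

## Compound list
1 | 3-hydroxy-3-methylglutaric acid (meglutol) | CC(O)(CC(=O)O)CC(=O)O | starting material
2 | dimethyl 3-hydroxy-3-methylglutarate | COC(=O)CC(C)(O)CC(=O)OC | intermediate
3 | (S)-3-hydroxy-5-methoxy-3-methyl-5-oxopentanoic acid | COC(=O)C[C@@](C)(O)CC(=O)O | intermediate
4 | (S)-(+)-abscisic acid | CC1(C)CC(=O)C=C(C)[C@]1(O)/C=C/C(C)=C\C(=O)O | starting material
5 | 9'-hydroxyabscisic acid, (1'R,6'S), CH2OH trans to the ring OH | OC[C@]1(C)CC(=O)C=C(C)[C@]1(O)/C=C/C(C)=C\C(=O)O | intermediate
6 | symmetric anhydride of 3 | COC(=O)C[C@@](C)(O)CC(=O)OC(=O)C[C@](C)(O)CC(=O)OC | intermediate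
7 | target CNP0274837.1 | COC(=O)C[C@@](C)(O)CC(=O)OC[C@]1(C)CC(=O)C=C(C)[C@]1(O)/C=C/C(C)=C\C(=O)O | target

## Step count
Total step count: 4. Longest linear sequence: 3 (1 to 2 to 3 to 7). The abscisic acid branch has 2 steps (4 to 5 to 7).

## Three steps most likely to fail

**1. Step 3 (the proposed new step).**
- Risk: no variant may reach useful 9' over 8' selectivity. Compound 5 may also be over-oxidised, or it may close to its bicyclic oxa-Michael isomer during the run.
- Fallback (known chemistry, from 4 back to 5): give up catalyst-controlled site selectivity and use the wild-type CYP707A3/ATR2 system with the same cofactor recycling. Its product spread is documented. The main path gives 8'-hydroxyabscisic acid F1, which isomerises by itself to (−)-phaseic acid F2, and the side path gives 5. The isomers are then separated rather than selected. F2 has lost the enone chromophore and elutes apart, so reversed-phase chromatography at pH 3 delivers 5, and unreacted 4 is recycled. Throughput per pass is low, but every operation is established.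

**2. Step 4.**
- Risk: the free dienoic acid of 5 may exchange with the anhydride, giving mixed anhydrides and abscisyl esters. The activated beta-hydroxy acid may form a beta-lactone. Compound 5 may cyclise before it is acylated.
- Fallback (from 5 back to 7): mask the acid first.
  - Esterify 5 under neutral conditions with O-allyl-N,N'-diisopropylisourea (THF, rt) to give allyl 9'-hydroxyabscisate F3.
  - Run a standard Steglich esterification (3, EDC·HCl, 4-(dimethylamino)pyridine, CH2Cl2, 0 °C). Only one carboxylic acid is now in the flask, and the product is the allyl ester of the target F4.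
  - Remove the allyl group with Pd(PPh3)4 (zerovalent palladium, 5 mol%) and morpholine in THF. This Tsuji–Trost allyl transfer leaves the methyl ester, the glutarate ester and the enone untouched and gives 7.

**3. Step 2.**
- Risk: ee may vary from batch to batch of the crude esterase, and over-hydrolysis to 1 is possible.
- Fallback (from 1 back to 3, bypassing 2): dehydrate 1 with N,N'-dicyclohexylcarbodiimide (EtOAc, rt) to 3-hydroxy-3-methylglutaric anhydride F5. Open this prochiral cyclic anhydride with methanol in the presence of quinidine (toluene, −50 °C), or with quinine if the opposite sense is found. This is an alkaloid-mediated desymmetrising alcoholysis, and it sets the same stereocenter by C–O bond formation instead of C–O bond cleavage.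

## Further compounds
F1 | step 3 | 8'-hydroxyabscisic acid, (1'R,6'R) | OC[C@@]1(C)CC(=O)C=C(C)[C@]1(O)/C=C/C(C)=C\C(=O)O
F2 | step 3 | (−)-phaseic acid | OC(=O)/C=C(C)\C=C\[C@]1(O)[C@]2(C)CC(=O)C[C@@]1(C)OC2
F3 | step 4 | allyl 9'-hydroxyabscisate, (1'R,6'S) | OC[C@]1(C)CC(=O)C=C(C)[C@]1(O)/C=C/C(C)=C\C(=O)OCC=C
F4 | step 4 | allyl ester of the target | COC(=O)C[C@@](C)(O)CC(=O)OC[C@]1(C)CC(=O)C=C(C)[C@]1(O)/C=C/C(C)=C\C(=O)OCC=C
F5 | step 2 | 3-hydroxy-3-methylglutaric anhydride | CC1(O)CC(=O)OC(=O)C1
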